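**Plan**

- The target 17 is an achiral diaryl ether. The retrosynthesis first removes the two C–Br bonds of ring B (C2 and C4; phenol numbering, OH on C1) and an O-acetyl group, then cuts ring B itself at C1–C6 and C4–C5.
- This cut is possible because ring B carries OH on C1 and the aryloxy oxygen on the neighbouring C6. C1–C4 map onto C3–C6 of a 3-acyloxy-2-pyrone; C6 and C5 map onto the oxygen-bearing and the terminal carbon of an aryl ethynyl ether.
- Forward, ring A is bought as guaiacol and tribrominated. Its phenol oxygen is elaborated (2-bromoethyl, vinyl, 2-bromovinyl ether) to the ynol ether 10, so the crowded diaryl ether C–O bond exists before ring B does.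
- Ring B then arises in one operation from 10 and 3-acetoxy-2-pyrone 12 by [4+2] cycloaddition and loss of CO2. Methanolysis and a phenol-directed dibromination finish the synthesis.
- The target has no stereocentre. The stereo-elements met on the way (Z alkene of 9, the stereocentre of 8, the bridgeheads of 13) are transient, and all selectivity to be controlled is regiochemical.

Key step: step 7

Remark on the chemistry: guaiacol is assumed to take up exactly three bromines at C4, C5 and C6 (OH on C1), C3 being the least activated and most crowded position; this point is taken up again under the risks.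

**Route**

Step 1
Reactants: 1 guaiacol (2-methoxyphenol)
Product: 4 2,3,4-tribromo-6-methoxyphenol, via 4-bromoguaiacol 2 (not isolated), via 4,5-dibromoguaiacol 3 (not isolated)
Conditions: Br2 (3.05 equiv), AcOH, 15 °C to rt, then 45 °C; aq. NaHSO3; recrystallisation
Reagents that add atoms: bromine, BrBr
Why: Electrophilic aromatic bromination in which OH directs to C4 and C6 and OMe to C5, while C3 (ortho to OMe only and flanked) stays free, so three equivalents should stop at the 4,5,6-tribromide.

Step 2
Reactants: 4 2,3,4-tribromo-6-methoxyphenol; 5 1,2-dibromoethane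
Product: 6 1,2,3-tribromo-4-(2-bromoethoxy)-5-methoxybenzene
Conditions: 5 (5 equiv), K2CO3 (2 equiv), MeCN, reflux
Reagents that add atoms: none
Why: Williamson ether synthesis (SN2) of the acidic, hindered phenoxide on a primary bromide, with the dihalide in excess so that a second displacement to the bis(aryloxy)ethane stays minor.

Step 3
Reactants: 6 1,2,3-tribromo-4-(2-bromoethoxy)-5-methoxybenzene
Product: 7 1,2,3-tribromo-4-(ethenyloxy)-5-methoxybenzene
Conditions: KOtBu (1.5 equiv), THF, 0 °C to rt
Reagents that add atoms: none
Why: E2 dehydrobromination by a bulky alkoxide, the standard passage from aryl 2-bromoethyl ethers to aryl vinyl ethers, in which bromide leaves far more readily than the aryloxide and the aryl C–Br bonds are untouched at this temperature.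

Step 4
Reactants: 7 1,2,3-tribromo-4-(ethenyloxy)-5-methoxybenzene
Product: 9 1,2,3-tribromo-4-{[(Z)-2-bromoethenyl]oxy}-5-methoxybenzene, via 1,2-dibromoethyl ether 8 (not isolated)
Conditions: Br2 (1.0 equiv), CH2Cl2, −78 °C; then i-Pr2NEt (2 equiv), −78 °C to rt (40 °C if slow)
Reagents that add atoms: bromine, BrBr
Why: Electrophilic addition of Br2 to the enol ether double bond (the tribrominated ring is too deactivated to compete) gives the α,β-dibromo ether 8, from which the hindered, non-nucleophilic amine removes HBr (acetal-type α-bromide and a proton of CH2Br) to the 2-bromovinyl ether, the Z isomer being the usual main product of this classical bromination–dehydrobromination.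

Step 5
Reactants: 9 1,2,3-tribromo-4-{[(Z)-2-bromoethenyl]oxy}-5-methoxybenzene
Product: 10 1,2,3-tribromo-4-(ethynyloxy)-5-methoxybenzene
Conditions: KOtBu (2.3 equiv), THF, −78 to 0 °C; aq. NH4Cl; filtered through basic Al2O3 and used at once as a toluene solution
Reagents that add atoms: none
Why: Base-induced anti-elimination of HBr from the (Z)-2-bromovinyl ether (the hydrogen on the oxygen-bearing carbon is trans to bromine) is the classical entry to alkynyl ethers, excess base covers the acidity of the terminal alkyne, and no alkyllithium is present that could exchange the aryl bromides.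

Step 6
Reactants: 11 3-hydroxy-2H-pyran-2-one
Product: 12 2-oxo-2H-pyran-3-yl acetate
Conditions: Ac2O (1.5 equiv), pyridine (2 equiv), CH2Cl2, 0 °C to rt
Reagents that add atoms: acetic anhydride, CC(=O)OC(C)=O
Why: O-Acylation (nucleophilic acyl substitution) of the enolic, phenol-like 3-hydroxyl group, which both protects it and makes the pyrone a more electron-poor diene for the cycloaddition.

Step 7
Reactants: 10 1,2,3-tribromo-4-(ethynyloxy)-5-methoxybenzene; 12 2-oxo-2H-pyran-3-yl acetate
Product: 14 2-(2,3,4-tribromo-6-methoxyphenoxy)phenyl acetate, via bridged lactone 13 (not isolated)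
Conditions: 12 (3 equiv), BHT (5 mol%), toluene, 110 °C under N2, 10 added by syringe pump over several hours (xylene, 140 °C if slow)
Reagents that add atoms: none
Why: The acetoxy-substituted 2-pyrone 12 serves as the electron-poor four-carbon partner and the aryl ynol ether 10 as the electron-rich two-carbon partner of a thermal, concerted but asynchronous inverse-electron-demand [4+2] cycloaddition, in which the nucleophilic terminal CH carbon of 10 bonds ahead to pyrone C6 and the oxygen-bearing alkyne carbon follows onto C3. The closest known reaction type is the Diels–Alder/retro-Diels–Alder benzannulation of 2-pyrones with alkynes, heteroatom-substituted ones included. Ring B closes as a six-membered carbocycle in this intermolecular [4+2] event (bonds C1–C6 and C4–C5 in phenol numbering), first as the 2-oxabicyclo[2.2.2]octadienone 13, and becomes aromatic when 13 expels CO2 by retro-[4+2], so no oxidant is needed. The two bridgehead stereocentres of 13 form as a racemate and disappear with the CO2, so 14 has no stereocentre to control. The selectivity required is orientation (ortho rather than meta dioxygenation), and it should follow from the matched polarisation of the partners: C6 is the electrophilic terminus of the pyrone dienoate and the carbon β to oxygen is the nucleophilic end of the ynol ether, the same sense in which 3-substituted 2-pyrones take up enol ethers. The aryl group on oxygen offers no C–H from which a retro-ene loss of ketene could start, and slow addition into excess 12 should keep self-condensation of 10 behind the cycloaddition.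

Step 8
Reactants: 14 2-(2,3,4-tribromo-6-methoxyphenoxy)phenyl acetate
Product: 15 2-(2,3,4-tribromo-6-methoxyphenoxy)phenol
Conditions: K2CO3 (0.2 equiv), MeOH, 0 °C to rt; dilute HCl work-up
Reagents that add atoms: none
Why: Base-catalysed transesterification (methanolysis) of an aryl acetate, which is far faster than any attack on the aryl bromides or the diaryl ether.

Step 9
Reactants: 15 2-(2,3,4-tribromo-6-methoxyphenoxy)phenol
Product: 17 2,4-dibromo-6-(2,3,4-tribromo-6-methoxyphenoxy)phenol, via para-monobromide 16 (not isolated)
Conditions: Br2 (2.05 equiv), CH2Cl2/AcOH, 0 °C to rt; aq. Na2S2O3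
Reagents that add atoms: bromine, BrBr
Why: Electrophilic aromatic bromination governed by the free OH of ring B, which activates its para (C4) and ortho (C2) positions far more than the twisted aryloxy group activates C3 and C5 or the methoxy group activates the single C–H of the thrice-brominated ring A, so two equivalents should stop at the target.

**Compound list**

1 | guaiacol (2-methoxyphenol) | COc1ccccc1O | starting material
2 | 4-bromo-2-methoxyphenol (4-bromoguaiacol) | COc1cc(Br)ccc1O | intermediate
3 | 4,5-dibromo-2-methoxyphenol (4,5-dibromoguaiacol) | COc1cc(Br)c(Br)cc1O | intermediate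
4 | 2,3,4-tribromo-6-methoxyphenol (4,5,6-tribromoguaiacol) | COc1cc(Br)c(Br)c(Br)c1O | intermediate
5 | 1,2-dibromoethane | BrCCBr | starting material
6 | 1,2,3-tribromo-4-(2-bromoethoxy)-5-methoxybenzene | COc1cc(Br)c(Br)c(Br)c1OCCBr | intermediate
7 | 1,2,3-tribromo-4-(ethenyloxy)-5-methoxybenzene | COc1cc(Br)c(Br)c(Br)c1OC=C | intermediate
8 | 1,2,3-tribromo-4-(1,2-dibromoethoxy)-5-methoxybenzene (racemic) | COc1cc(Br)c(Br)c(Br)c1OC(Br)CBr | intermediate
9 | 1,2,3-tribromo-4-{[(Z)-2-bromoethenyl]oxy}-5-methoxybenzene | COc1cc(Br)c(Br)c(Br)c1O/C=C\Br | intermediate
10 | 1,2,3-tribromo-4-(ethynyloxy)-5-methoxybenzene | COc1cc(Br)c(Br)c(Br)c1OC#C | intermediate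
11 | 3-hydroxy-2H-pyran-2-one | O=c1occcc1O | starting material
12 | 2-oxo-2H-pyran-3-yl acetate (3-acetoxy-2-pyrone) | CC(=O)Oc1cccoc1=O | intermediate
13 | 3-oxo-8-(2,3,4-tribromo-6-methoxyphenoxy)-2-oxabicyclo[2.2.2]octa-5,7-dien-4-yl acetate (racemic) | CC(=O)OC12C(=O)OC(C=C1)C=C2Oc1c(OC)cc(Br)c(Br)c1Br | intermediate
14 | 2-(2,3,4-tribromo-6-methoxyphenoxy)phenyl acetate | CC(=O)Oc1ccccc1Oc1c(OC)cc(Br)c(Br)c1Br | intermediate
15 | 2-(2,3,4-tribromo-6-methoxyphenoxy)phenol | Oc1ccccc1Oc1c(OC)cc(Br)c(Br)c1Br | intermediate
16 | 4-bromo-2-(2,3,4-tribromo-6-methoxyphenoxy)phenol | Oc1ccc(Br)cc1Oc1c(OC)cc(Br)c(Br)c1Br | intermediate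
17 | 2,4-dibromo-6-(2,3,4-tribromo-6-methoxyphenoxy)phenol | COc1cc(Br)c(Br)c(Br)c1Oc1cc(Br)cc(Br)c1O | target

**Count**

Total step count: 9. Longest linear sequence: 8 steps (steps 1 to 5, then 7, 8 and 9); step 6 is a one-step side branch.

**Steps most likely to fail**

Step 7. The cycloaddition may be slower than the thermal self-condensation of the terminal ynol ether, or the two partners may combine in part with the reverse orientation. The fallback gives up the cycloaddition and makes the diaryl ether C–O bond directly. It sets out from 4, which is heated with 2-fluorobenzaldehyde (O=Cc1ccccc1F) and K2CO3 in N,N-dimethylacetamide at about 130 °C. Nucleophilic aromatic substitution of the fluoride ortho to the formyl group should give 2-(2,3,4-tribromo-6-methoxyphenoxy)benzaldehyde F1. Baeyer–Villiger oxidation with mCPBA in CH2Cl2, aryl migration being favoured by the ortho aryloxy donor, should give 2-(2,3,4-tribromo-6-methoxyphenoxy)phenyl formate F2. Methanolysis with catalytic K2CO3 returns to the route at 15.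

Step 5. tert-Butoxide may add to the newly formed ynol ether or metalate the ring C–H next to bromine (halogen migration or aryne formation), and the terminal alkyne may oligomerise on concentration. The fallback keeps the ring construction but postpones the alkyne oxidation level until after ring closure. It sets out from 9, which is heated with 12 and 2,6-lutidine in xylene at about 140 °C. The cycloaddition should take the same orientation and give 7-bromo-3-oxo-8-(2,3,4-tribromo-6-methoxyphenoxy)-2-oxabicyclo[2.2.2]oct-5-en-4-yl acetate F3 (racemic, bromine and aryloxy cis). Loss of CO2 should give 5-bromo-6-(2,3,4-tribromo-6-methoxyphenoxy)cyclohexa-1,3-dien-1-yl acetate F4. Loss of HBr from F4, the allylic bromide being the better leaving group compared with the aryloxide, aromatises the ring and returns to the route at 14.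

Step 1. The second and third brominations may not follow the order C4, C5, C6 cleanly, or bromination may run on to the tetrabromide. Isomeric or over-brominated phenols would then be carried unnoticed through the whole sequence. The fallback fixes the bromine para to the methoxy group first, under protecting-group control. It sets out from 1, which is acetylated (Ac2O, pyridine) to 2-methoxyphenyl acetate F5. Bromination with Br2 in AcOH, now directed para to OMe because the acetoxy group is the weaker donor, should give 5-bromo-2-methoxyphenyl acetate F6. Methanolysis (K2CO3, MeOH) should give 5-bromo-2-methoxyphenol F7, which can also be bought. Two equivalents of Br2 in AcOH then fill only the positions para and ortho to the free OH, passing through 3 and returning to the route at 4.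

**Further compounds**

F1 | step 7 | 2-(2,3,4-tribromo-6-methoxyphenoxy)benzaldehyde | COc1cc(Br)c(Br)c(Br)c1Oc1ccccc1C=O
F2 | step 7 | 2-(2,3,4-tribromo-6-methoxyphenoxy)phenyl formate | COc1cc(Br)c(Br)c(Br)c1Oc1ccccc1OC=O
F3 | step 5 | 7-bromo-3-oxo-8-(2,3,4-tribromo-6-methoxyphenoxy)-2-oxabicyclo[2.2.2]oct-5-en-4-yl acetate (racemic, 7,8-cis) | CC(=O)OC12C(=O)OC(C=C1)C(Br)C2Oc1c(OC)cc(Br)c(Br)c1Br
F4 | step 5 | 5-bromo-6-(2,3,4-tribromo-6-methoxyphenoxy)cyclohexa-1,3-dien-1-yl acetate (racemic, cis) | CC(=O)OC1=CC=CC(Br)C1Oc1c(OC)cc(Br)c(Br)c1Br
F5 | step 1 | 2-methoxyphenyl acetate | COc1ccccc1OC(C)=O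
F6 | step 1 | 5-bromo-2-methoxyphenyl acetate | COc1ccc(Br)cc1OC(C)=O
F7 | step 1 | 5-bromo-2-methoxyphenol | COc1ccc(Br)cc1O
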